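If the last reading of the red run, at 3.00 d, shows D and J summing to 68.0%, then about a third of the E charged stands in neither column, and two of us at the board read that gap differently.

all flasks: E 0.10 M
- red: Z 3 equiv; run made earlier
- flask: Z 2.00 equiv; time 30 d

- red (time / d: D / %, J / %): 0.250: 28, 0; 0.417: 33, 0; 0.625: 42, 7; 1.04: 51, 12; 1.67: 49, 17; 3.00: 41, 27

(scatter of a reading: 2 percentage points)

- equivalents of Z to E, everything else as given, that leave most D at 30 d
- the amount of D then, in percent of the E charged
- the amount of D with the amounts as given

- the numbers in the tables scatter by 2 percentage points (one standard deviation)
- a reading or a percentage of J counts all its forms, free or not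

The forecast takes the gap to be E still held in balance with D, by what “looks like a fast reversible step”. It gives 7% of D for the flask as charged, and a best of 8.5% at 1.5 equiv.

My own view is that the gap is lost for good, the pool of D plus J stays where the red run shows it, and each D drains into J with a second Z. Between 1.04 d and 3.00 d the red run then has a mean free Z of 2.15 equivalents. The rise of J over the mean D, divided by that free Z, gives the drain constant, the pseudo-first-order drain of D per equivalent of free Z: 0.0774 d⁻¹, a reading with the scatter of its points.

Multiply it by the mean free Z and the time to get the drain number; the share of the pool still D is e to the minus that number. The zero of the scale is the even flask, D equal to J, at 0.693. For the flask, mean free Z is about 0.980 equivalents, so the drain number is 2.28, well above even, and D comes to 6.99%. That matches the forecast's n by another road. We part lower down: the drain number shrinks with Z, so I put the best charge below 1.5 equiv, with more D than 8.5%.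

The flask gives 4.46% of D, and the best is 19.1% at 0.627 equiv.

    E + Z → D + X (k = 0.216 L mol⁻¹ h⁻¹)
    2 E → L (k = 0.283 L mol⁻¹ h⁻¹)
    Q ⇌ J, rate k3*(cs3 - [J]) while solid is left; crystals form when [J] > cs3 (solubility = 24.0 mM, k = 0.412 h⁻¹)
    Z + D → J + X (k = 0.0384 L mol⁻¹ h⁻¹)

In the flask the gap was L, 38.9% of the E charged, with E at 0% after 30.0 d. The forecast's best charge stands above the flask's, while its 7% for the flask as charged held within the margin. The flask's own D share reads a drain number of 2.62. In the neighbour with 0.500 equiv of Z, mean free Z of 0.165 equivalents and the drain constant give a drain number of 0.383, so a D share of 68.2%. That neighbour holds 18.6% of D beside 9.94% of J, a share of 65.2%.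

The runs are simulated on assumed constants.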